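Everything rests on disconnecting C1–C2 of the cyclohexene (C1 acyl, C2 prenyl, C3 methyl, C6 phenyl). In that ring the C1 carbonyl and the C3=C4 double bond make up a γ,δ-unsaturated carbonyl unit, the mark of a [3,3] shift from an allylic ester oxygen once bound to C4. With ester and allylic oxygen tied into the cis-4-phenyl-6-alkenyl δ-lactone 11 (E trisubstituted side-chain alkene), a single Ireland–Claisen rearrangement forms C1–C2, closes the carbocycle, sets C1 and C2 relative to C6 and frees the carboxyl group that becomes the aryl ketone. The benzofuran is attached afterwards as its 7-lithio derivative.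

Key step: step 5

Assumption: the bifunctional cinchona catalyst of step 2 is used as the pseudoenantiomer (quinine- or quinidine-derived) that delivers the (R)-hemiester 5, and 2,4-dihydroxy-6-methoxybenzaldehyde 17 is purchased.

Remark on structures: visnagin is not used as the aryl source. Its benzofuran carries the carbon substituent at C5 (between OMe and OH), whereas the target is acylated at C7 (between OH and the furan oxygen), and direct lithiation of a 4-methoxy-6-(methoxymethoxy)benzofuran would compete at C2 and C5. The C7 nucleophile is therefore made from bromide 24, whose bromine is placed between two MOM ethers before the furan is closed. The carbinol centre of lactone 11 is set by a catalyst-controlled ketone reduction, not by addition to an aldehyde. The lactone and the carbocycle made from it are both six-membered.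

Step 1
Reactants: 1 prop-1-yn-1-ylmagnesium bromide; 2 1-bromo-3-methylbut-2-ene
Product: 3 6-methylhept-5-en-2-yne
Conditions: CuBr·SMe2 (5 mol %), THF, 0 °C → rt
Reagents that add atoms: none
Why: Copper(I)-catalysed coupling of the alkynyl Grignard reagent with the allylic bromide should take place at the unhindered primary carbon (SN2) and give the skipped enyne.

Step 2
Reactants: 4 3-phenylglutaric anhydride
Product: 5 (3R)-5-methoxy-5-oxo-3-phenylpentanoic acid
Conditions: MeOH (10 equiv), bifunctional cinchona sulfonamide catalyst (10 mol %), MTBE, −20 °C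
Reagents that add atoms: methanol, CO
Why: In this catalytic desymmetrising alcoholysis the catalyst activates methanol by general-base catalysis and one of the two enantiotopic carbonyl groups by hydrogen bonding, so the ring should open on one side only and set the benzylic stereocentre as R.

Step 3
Reactants: 5 (3R)-5-methoxy-5-oxo-3-phenylpentanoic acid; 3 6-methylhept-5-en-2-yne
Product: 9 methyl (3R,6E)-6,10-dimethyl-5-oxo-3-phenylundeca-6,9-dienoate, via acid chloride 6 (not isolated), via alkenylzirconocene chloride 7 (not isolated), via alkenylzinc chloride 8 (not isolated)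
Conditions: (a) 5, (COCl)2, cat. DMF, CH2Cl2, 0 °C → rt, evaporate; (b) 3 (1.5 equiv), Cp2Zr(H)Cl (1.6 equiv), THF, rt → 45 °C; (c) ZnCl2, then 6, Pd(PPh3)4 (5 mol %), THF, 0 °C → rt
Reagents that add atoms: none
Why: Hydrozirconation with the Schwartz reagent adds H and Zr syn across the alkyne with Zr on the methyl-bearing carbon after thermal equilibration, and Zr-to-Zn transmetalation followed by Negishi acylation transfers the alkenyl group with retention, so the E trisubstituted enone should form while the methyl ester and the benzylic stereocentre stay untouched.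

Step 4
Reactants: 9 methyl (3R,6E)-6,10-dimethyl-5-oxo-3-phenylundeca-6,9-dienoate
Product: 11 (4R,6R)-6-[(2E)-6-methylhepta-2,5-dien-2-yl]-4-phenyloxan-2-one, via hydroxy ester 10 (not isolated)
Conditions: (S)-Me-CBS (20 mol %), catecholborane, PhMe, −78 °C; aqueous work-up; then PPTS (10 mol %), PhMe, 60 °C
Reagents that add atoms: none
Why: Corey–Bakshi–Shibata reduction delivers hydride to the enone carbonyl under catalyst control (α-methylalkenyl as the large group, CH2 as the small one) and should give the 5R carbinol irrespective of the remote C3 centre, after which mild acid-catalysed lactonisation of the δ-hydroxy ester gives the cis-4,6-disubstituted lactone.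

Step 5
Reactants: 11 (4R,6R)-6-[(2E)-6-methylhepta-2,5-dien-2-yl]-4-phenyloxan-2-one
Product: 14 (1R,2S,6R)-3-methyl-2-(3-methylbut-2-en-1-yl)-6-phenylcyclohex-3-ene-1-carboxylic acid, via silyl ketene acetal 12 (not isolated), via silyl ester 13 (not isolated)
Conditions: LDA (1.2 equiv), TBSCl (1.5 equiv), DMPU, THF, −78 °C; then PhMe, 105 °C; then AcOH–THF–H2O, rt
Reagents that add atoms: none
Why: LDA removes an α-proton at C3 of lactone 11 and in situ O-silylation gives cyclic silyl ketene acetal 12, whose enol ether geometry is fixed by the ring. On heating, the C6 alkenyl group turns axial and the unit C3=C2–O1–C6–C(Me)=CH undergoes a concerted [3,3] sigmatropic shift, an Ireland–Claisen rearrangement of a lactone silyl ketene acetal, for which the known conversion of 6-alkenyl δ-lactone ketene acetals into cyclohex-3-enecarboxylic acids is the closest precedent. The cyclohexene is closed by the shift itself: lactone C3 bonds to the alkene CH while O1–C6 breaks, through a boat, bicyclo[2.2.2]-like transition state (a chair cannot be reached across the two-atom tether), so the six-membered lactone is exchanged for a six-membered carbocycle made of lactone C3–C6 and the two alkene carbons, with O1 and C2 extruded as the carboxyl group. The new C1 stereocentre is controlled by the lactone C6 carbinol centre, because bonding must occur on the ring face that carries the alkenyl group; the phenyl group on that same face (cis lactone) therefore ends opposite the carboxyl group, i.e. trans. The new C2 stereocentre is controlled by the E alkene geometry, which in the boat turns the prenyl CH2 towards the carboxyl-bearing bridge (cis to CO2H) and the vinylic H towards the phenyl-bearing bridge. The step needs complete transfer of the carbinol configuration, which the cis lactone and the E alkene of 11 secure, and O- over C-silylation, favoured by in situ trapping with TBSCl/DMPU; mild aqueous acetic acid then hydrolyses silyl ester 13 to acid 14.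

Step 6
Reactants: 14 (1R,2S,6R)-3-methyl-2-(3-methylbut-2-en-1-yl)-6-phenylcyclohex-3-ene-1-carboxylic acid
Product: 15 [(1R,2S,6R)-3-methyl-2-(3-methylbut-2-en-1-yl)-6-phenylcyclohex-3-en-1-yl]methanol
Conditions: LiAlH4, THF, 0 °C → rt
Reagents that add atoms: none
Why: Lithium aluminium hydride reduction of the carboxylic acid to the primary alcohol leaves the trisubstituted alkenes and the three stereocentres untouched.

Step 7
Reactants: 15 [(1R,2S,6R)-3-methyl-2-(3-methylbut-2-en-1-yl)-6-phenylcyclohex-3-en-1-yl]methanol
Product: 16 (1R,2S,6R)-3-methyl-2-(3-methylbut-2-en-1-yl)-6-phenylcyclohex-3-ene-1-carbaldehyde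
Conditions: Dess–Martin periodinane, CH2Cl2, 0 °C → rt
Reagents that add atoms: none
Why: Dess–Martin oxidation under non-enolising conditions should give the aldehyde without epimerising C1, whose trans relationship to the C6 phenyl group is in any case the more stable arrangement.

Step 8
Reactants: 17 2,4-dihydroxy-6-methoxybenzaldehyde
Product: 18 2-methoxy-4,6-bis(methoxymethoxy)benzaldehyde
Conditions: NaH, MOMCl, DMF, 0 °C → rt
Reagents that add atoms: chloromethyl methyl ether, COCCl
Why: Double Williamson alkylation of the phenoxides with chloromethyl methyl ether protects both hydroxyl groups as MOM acetals, which later serve as the two directing groups.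

Step 9
Reactants: 18 2-methoxy-4,6-bis(methoxymethoxy)benzaldehyde
Product: 19 1-methoxy-2-(2-methoxyethenyl)-3,5-bis(methoxymethoxy)benzene (E/Z mixture)
Conditions: MeOCH2PPh3Cl, KOt-Bu, THF, 0 °C → rt
Reagents that add atoms: (methoxymethyl)triphenylphosphonium chloride, COC[P+](c1ccccc1)(c1ccccc1)c1ccccc1.[Cl-]
Why: Wittig methoxymethylenation converts the aldehyde into an enol ether (alkene geometry irrelevant), a masked arylacetaldehyde that carries the two future furan carbons.

Step 10
Reactants: 19 1-methoxy-2-(2-methoxyethenyl)-3,5-bis(methoxymethoxy)benzene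
Product: 21 2-bromo-5-methoxy-4-(2-methoxyethenyl)-1,3-bis(methoxymethoxy)benzene, via aryllithium 20 (not isolated)
Conditions: n-BuLi, THF, 0 °C; then BrCH2CH2Br, −78 °C → rt
Reagents that add atoms: 1,2-dibromoethane, BrCCBr
Why: Directed ortho-metalation occurs at the one ring position flanked by two MOM ethers and the aryllithium abstracts bromine from 1,2-dibromoethane, so the halogen is placed unambiguously at the future C7.

Step 11
Reactants: 21 2-bromo-5-methoxy-4-(2-methoxyethenyl)-1,3-bis(methoxymethoxy)benzene
Product: 23 7-bromo-4-methoxy-1-benzofuran-6-ol, via cyclic acetal 22 (not isolated)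
Conditions: HCl, MeOH, 65 °C; then TsOH·H2O (cat.), PhMe, 80 °C
Reagents that add atoms: none
Why: Acid cleaves both MOM acetals, the phenol next to the side chain adds to the protonated enol ether (oxocarbenium ion) to give a cyclic acetal, and loss of methanol aromatises it to the benzofuran (cyclodehydration), which leaves the bromine at C7 between the furan oxygen and the free 6-OH.

Step 12
Reactants: 23 7-bromo-4-methoxy-1-benzofuran-6-ol
Product: 24 7-bromo-4-methoxy-6-(methoxymethoxy)-1-benzofuran
Conditions: MOMCl, i-Pr2NEt, CH2Cl2, 0 °C → rt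
Reagents that add atoms: chloromethyl methyl ether, COCCl
Why: MOM protection of the phenol (Williamson alkylation) masks the acidic OH and provides a chelating ortho group for the aryllithium.

Step 13
Reactants: 24 7-bromo-4-methoxy-6-(methoxymethoxy)-1-benzofuran; 16 (1R,2S,6R)-3-methyl-2-(3-methylbut-2-en-1-yl)-6-phenylcyclohex-3-ene-1-carbaldehyde
Product: 26 [4-methoxy-6-(methoxymethoxy)-1-benzofuran-7-yl][(1R,2S,6R)-3-methyl-2-(3-methylbut-2-en-1-yl)-6-phenylcyclohex-3-en-1-yl]methanol (both carbinol epimers), via aryllithium 25 (not isolated)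
Conditions: 24, n-BuLi, THF, −78 °C; then 16, −78 → −40 °C; H2O
Reagents that add atoms: none
Why: Bromine–lithium exchange at −78 °C is faster than deprotonation of the furan C2–H and gives the C7 aryllithium regiospecifically, which adds 1,2 to the aldehyde; the new carbinol centre forms as a mixture of epimers that the next step erases.

Step 14
Reactants: 26 [4-methoxy-6-(methoxymethoxy)-1-benzofuran-7-yl][(1R,2S,6R)-3-methyl-2-(3-methylbut-2-en-1-yl)-6-phenylcyclohex-3-en-1-yl]methanol
Product: 27 [4-methoxy-6-(methoxymethoxy)-1-benzofuran-7-yl][(1R,2S,6R)-3-methyl-2-(3-methylbut-2-en-1-yl)-6-phenylcyclohex-3-en-1-yl]methanone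
Conditions: Dess–Martin periodinane, CH2Cl2, rt
Reagents that add atoms: none
Why: Dess–Martin oxidation of the secondary benzylic alcohol should give the aryl ketone under conditions that leave the MOM acetal, the furan, the alkenes and the C1 stereocentre intact.

Step 15
Reactants: 27 [4-methoxy-6-(methoxymethoxy)-1-benzofuran-7-yl][(1R,2S,6R)-3-methyl-2-(3-methylbut-2-en-1-yl)-6-phenylcyclohex-3-en-1-yl]methanone
Product: 28 (6-hydroxy-4-methoxy-1-benzofuran-7-yl)[(1R,2S,6R)-3-methyl-2-(3-methylbut-2-en-1-yl)-6-phenylcyclohex-3-en-1-yl]methanone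
Conditions: HCl (cat.), MeOH, 40 °C
Reagents that add atoms: none
Why: Acid-catalysed transacetalisation to methanol removes the MOM group, assisted by the neighbouring carbonyl, under conditions mild enough for the two trisubstituted alkenes, and frees the hydrogen-bonded 6-OH of the target.

Compound list

1 | prop-1-yn-1-ylmagnesium bromide | CC#C[Mg]Br | starting material
2 | 1-bromo-3-methylbut-2-ene | CC(C)=CCBr | starting material
3 | 6-methylhept-5-en-2-yne | CC#CCC=C(C)C | intermediate
4 | 3-phenylglutaric anhydride (4-phenyloxane-2,6-dione) | O=C1CC(c2ccccc2)CC(=O)O1 | starting material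
5 | (3R)-5-methoxy-5-oxo-3-phenylpentanoic acid | COC(=O)C[C@H](c1ccccc1)CC(=O)O | intermediate
6 | methyl (3S)-5-chloro-5-oxo-3-phenylpentanoate (same spatial arrangement as 5; descriptor changes by CIP priority only) | COC(=O)C[C@H](c1ccccc1)CC(=O)Cl | intermediate
7 | chlorobis(cyclopentadienyl)[(2E)-6-methylhepta-2,5-dien-2-yl]zirconium | Cl[Zr](C1C=CC=C1)(C1C=CC=C1)/C(C)=C/CC=C(C)C | intermediate
8 | chloro[(2E)-6-methylhepta-2,5-dien-2-yl]zinc | Cl[Zn]/C(C)=C/CC=C(C)C | intermediate
9 | methyl (3R,6E)-6,10-dimethyl-5-oxo-3-phenylundeca-6,9-dienoate | COC(=O)C[C@H](c1ccccc1)CC(=O)/C(C)=C/CC=C(C)C | intermediate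
10 | methyl (3R,5R,6E)-5-hydroxy-6,10-dimethyl-3-phenylundeca-6,9-dienoate | COC(=O)C[C@H](c1ccccc1)C[C@@H](O)/C(C)=C/CC=C(C)C | intermediate
11 | (4R,6R)-6-[(2E)-6-methylhepta-2,5-dien-2-yl]-4-phenyloxan-2-one | O=C1C[C@H](c2ccccc2)C[C@@H](O1)/C(C)=C/CC=C(C)C | intermediate
12 | tert-butyldimethyl({(2R,4R)-2-[(2E)-6-methylhepta-2,5-dien-2-yl]-4-phenyl-3,4-dihydro-2H-pyran-6-yl}oxy)silane | CC(C)(C)[Si](C)(C)OC1=C[C@H](c2ccccc2)C[C@@H](O1)/C(C)=C/CC=C(C)C | intermediate
13 | tert-butyldimethylsilyl (1R,2S,6R)-3-methyl-2-(3-methylbut-2-en-1-yl)-6-phenylcyclohex-3-ene-1-carboxylate | CC(C)(C)[Si](C)(C)OC(=O)[C@@H]1[C@H](CC=C(C)C)C(C)=CC[C@H]1c1ccccc1 | intermediate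
14 | (1R,2S,6R)-3-methyl-2-(3-methylbut-2-en-1-yl)-6-phenylcyclohex-3-ene-1-carboxylic acid | OC(=O)[C@@H]1[C@H](CC=C(C)C)C(C)=CC[C@H]1c1ccccc1 | intermediate
15 | [(1R,2S,6R)-3-methyl-2-(3-methylbut-2-en-1-yl)-6-phenylcyclohex-3-en-1-yl]methanol | OC[C@@H]1[C@H](CC=C(C)C)C(C)=CC[C@H]1c1ccccc1 | intermediate
16 | (1R,2S,6R)-3-methyl-2-(3-methylbut-2-en-1-yl)-6-phenylcyclohex-3-ene-1-carbaldehyde | O=C[C@@H]1[C@H](CC=C(C)C)C(C)=CC[C@H]1c1ccccc1 | intermediate
17 | 2,4-dihydroxy-6-methoxybenzaldehyde | COc1cc(O)cc(O)c1C=O | starting material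
18 | 2-methoxy-4,6-bis(methoxymethoxy)benzaldehyde | O=Cc1c(OC)cc(OCOC)cc1OCOC | intermediate
19 | 1-methoxy-2-(2-methoxyethenyl)-3,5-bis(methoxymethoxy)benzene (E/Z mixture) | COC=Cc1c(OC)cc(OCOC)cc1OCOC | intermediate
20 | [4-methoxy-3-(2-methoxyethenyl)-2,6-bis(methoxymethoxy)phenyl]lithium | COC=Cc1c(OC)cc(OCOC)c([Li])c1OCOC | intermediate
21 | 2-bromo-5-methoxy-4-(2-methoxyethenyl)-1,3-bis(methoxymethoxy)benzene | COC=Cc1c(OC)cc(OCOC)c(Br)c1OCOC | intermediate
22 | 7-bromo-2,4-dimethoxy-2,3-dihydro-1-benzofuran-6-ol (racemic) | COC1Cc2c(OC)cc(O)c(Br)c2O1 | intermediate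
23 | 7-bromo-4-methoxy-1-benzofuran-6-ol | COc1cc(O)c(Br)c2occc12 | intermediate
24 | 7-bromo-4-methoxy-6-(methoxymethoxy)-1-benzofuran | COCOc1cc(OC)c2ccoc2c1Br | intermediate
25 | [4-methoxy-6-(methoxymethoxy)-1-benzofuran-7-yl]lithium | [Li]c1c(OCOC)cc(OC)c2ccoc12 | intermediate
26 | [4-methoxy-6-(methoxymethoxy)-1-benzofuran-7-yl][(1R,2S,6R)-3-methyl-2-(3-methylbut-2-en-1-yl)-6-phenylcyclohex-3-en-1-yl]methanol (both carbinol epimers) | COCOc1cc(OC)c2ccoc2c1C(O)[C@@H]1[C@H](CC=C(C)C)C(C)=CC[C@H]1c1ccccc1 | intermediate
27 | [4-methoxy-6-(methoxymethoxy)-1-benzofuran-7-yl][(1R,2S,6R)-3-methyl-2-(3-methylbut-2-en-1-yl)-6-phenylcyclohex-3-en-1-yl]methanone | COCOc1cc(OC)c2ccoc2c1C(=O)[C@@H]1[C@H](CC=C(C)C)C(C)=CC[C@H]1c1ccccc1 | intermediate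
28 | (6-hydroxy-4-methoxy-1-benzofuran-7-yl)[(1R,2S,6R)-3-methyl-2-(3-methylbut-2-en-1-yl)-6-phenylcyclohex-3-en-1-yl]methanone | COc1cc(O)c(C(=O)[C@@H]2[C@H](CC=C(C)C)C(C)=CC[C@H]2c2ccccc2)c2occc12 | target

Total step count: 15. Longest linear sequence: 9 steps (steps 2–7 and 13–15, from anhydride 4).

Steps most likely to fail

Step 5. The strained boat transition state may be reached only at temperatures where ketene acetal 12 desilylates, or the lactone enolate may self-condense before it is silylated, so that little rearranged acid forms. The fallback builds the ring by an enantioselective Diels–Alder reaction; it sets out from alkenylzirconocene 7 and bromide 24 and comes back at target 28. Pd-catalysed coupling of 7 with vinyl bromide (ZnCl2 co-catalyst) would give (3E)-3,7-dimethylocta-1,3,6-triene F1. Aryllithium 25, made from 24 as in step 13, would add to cinnamaldehyde to give (2E)-1-[4-methoxy-6-(methoxymethoxy)-1-benzofuran-7-yl]-3-phenylprop-2-en-1-ol F2. MnO2 would oxidise this to (2E)-1-[4-methoxy-6-(methoxymethoxy)-1-benzofuran-7-yl]-3-phenylprop-2-en-1-one F3, and HCl in MeOH would free (2E)-1-(6-hydroxy-4-methoxy-1-benzofuran-7-yl)-3-phenylprop-2-en-1-one F4. Cycloaddition of F4 with F1 under a chiral BINOL–borate Lewis acid bound to the chelating hydroxy ketone (the BINOL enantiomer that gives the 1R,2S,6R adduct) should then give 28. The endo transition state places acyl cis to prenyl and the E dienophile places acyl trans to phenyl; the regioisomeric adduct (prenyl next to phenyl) would have to be separated.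

Step 3. Hydrozirconation may deliver zirconium partly to the other alkyne carbon, and acyl transfer to the hindered alkenyl metal may be slow, so that regioisomeric or reduced by-products contaminate the enone. The fallback separates the two problems; it sets out from alkenylzirconocene 7 and acid chloride 6 and comes back at enone 9. Iodinolysis of 7 would give (2E)-2-iodo-6-methylhepta-2,5-diene F5, which can be purified. Reduction of 6 with LiAlH(Ot-Bu)3 at −78 °C would give methyl (3R)-5-oxo-3-phenylpentanoate F6. Nozaki–Hiyama–Kishi coupling of F5 with F6 (CrCl2, cat. NiCl2, DMF) would give methyl (3R,6E)-5-hydroxy-6,10-dimethyl-3-phenylundeca-6,9-dienoate F7 as both C5 epimers, and Dess–Martin oxidation would return to 9.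

Step 13. The hindered, basic aryllithium may deprotonate the α-branched aldehyde (enolisation with partial epimerisation at C1) instead of adding to it. The fallback forms the ketone at the acid oxidation level; it sets out from acid 14 and aryllithium 25 and comes back at ketone 27. Oxalyl chloride with cat. DMF would convert 14 into (1R,2S,6R)-3-methyl-2-(3-methylbut-2-en-1-yl)-6-phenylcyclohex-3-ene-1-carbonyl chloride F8. Transmetalation of 25 with ZnCl2 would give chloro[4-methoxy-6-(methoxymethoxy)-1-benzofuran-7-yl]zinc F9. Pd-catalysed Negishi acylation of F8 with F9 should give 27 directly, so that steps 6, 7 and 14 are not needed.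

Further compounds

F1 | step 5 | (3E)-3,7-dimethylocta-1,3,6-triene | C=C/C(C)=C/CC=C(C)C
F2 | step 5 | (2E)-1-[4-methoxy-6-(methoxymethoxy)-1-benzofuran-7-yl]-3-phenylprop-2-en-1-ol (racemic) | COCOc1cc(OC)c2ccoc2c1C(O)/C=C/c1ccccc1
F3 | step 5 | (2E)-1-[4-methoxy-6-(methoxymethoxy)-1-benzofuran-7-yl]-3-phenylprop-2-en-1-one | COCOc1cc(OC)c2ccoc2c1C(=O)/C=C/c1ccccc1
F4 | step 5 | (2E)-1-(6-hydroxy-4-methoxy-1-benzofuran-7-yl)-3-phenylprop-2-en-1-one | COc1cc(O)c(C(=O)/C=C/c2ccccc2)c2occc12
F5 | step 3 | (2E)-2-iodo-6-methylhepta-2,5-diene | C/C(I)=C\CC=C(C)C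
F6 | step 3 | methyl (3R)-5-oxo-3-phenylpentanoate | COC(=O)C[C@H](c1ccccc1)CC=O
F7 | step 3 | methyl (3R,6E)-5-hydroxy-6,10-dimethyl-3-phenylundeca-6,9-dienoate (both C5 epimers) | COC(=O)C[C@H](c1ccccc1)CC(O)/C(C)=C/CC=C(C)C
F8 | step 13 | (1R,2S,6R)-3-methyl-2-(3-methylbut-2-en-1-yl)-6-phenylcyclohex-3-ene-1-carbonyl chloride | ClC(=O)[C@@H]1[C@H](CC=C(C)C)C(C)=CC[C@H]1c1ccccc1
F9 | step 13 | chloro[4-methoxy-6-(methoxymethoxy)-1-benzofuran-7-yl]zinc | Cl[Zn]c1c(OCOC)cc(OC)c2ccoc12
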